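**Plan**

1. Retrosynthesis: the three flavone phenols are capped as methyl ethers and the coumarin C3=C4 bond is taken back to the dihydro level. The only skeletal cut is then the biaryl bond between coumarin C6 and flavone C8, which leads to two purchasable bicycles.
2. Forward: apigenin 1 is permethylated to 2 and umbelliferone 3 is hydrogenated to phenol 4. An anodic dehydrogenative phenol–arene cross-coupling (via phenoxyl radical 5) joins 4 and 2 to biaryl 6 with neither halide nor boron. DDQ (via quinone methide 7) restores the coumarin in 8, and BBr3 (via borate 9) frees the phenols to give target 10.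
3. Enabling feature: flavone C8–H lies on ring A between ring oxygen O1 and the C7 oxygen, para to the C5 oxygen and only meta to the carbonyl-bearing C4a, so it is the most nucleophilic and least shielded CH of that half. Coumarin C6 is ortho to the free C7 hydroxyl, para to lactone oxygen O1, and has a single ortho neighbour.
4. Temporary oxidation level: with the pyranone of the coumarin half saturated, its phenol is the most easily oxidized group present, spin can no longer delocalize to C3, and the para position C4a is blocked, so the radical can bond only at an ortho carbon.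
5. Stereochemistry: the target has no stereocenter; the biaryl axis is not controlled.

Key step: step 3

Assumption: the target SMILES gives no descriptor for the biaryl axis (three ortho oxygen substituents), so the axis is treated as configurationally unspecified and no atroposelective control is attempted.

**Route**

Step 1
Reactants: 1 apigenin
Product: 2 4',5,7-tri-O-methylapigenin (5,7-dimethoxy-2-(4-methoxyphenyl)-4H-chromen-4-one)
Conditions: Me2SO4 (6 equiv), K2CO3 (6 equiv), acetone, reflux, 24–48 h
Reagents that add atoms: dimethyl sulfate, COS(=O)(=O)OC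
Why: Williamson etherification of the three phenoxides, with excess reagent and prolonged reflux to methylate the C5 hydroxyl that is hydrogen-bonded to the C4 carbonyl; no stereocenter is formed.

Step 2
Reactants: 3 umbelliferone (7-hydroxy-2H-chromen-2-one)
Product: 4 7-hydroxychroman-2-one (7-hydroxy-3,4-dihydrocoumarin)
Conditions: H2 (1 atm), 10% Pd/C, EtOAc–AcOH, rt
Reagents that add atoms: none
Why: Heterogeneous catalytic hydrogenation should saturate only the conjugated C3=C4 alkene of the pyranone, the benzene ring and the lactone being untouched in a non-nucleophilic solvent; no stereocenter is formed.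

Step 3
Reactants: 4 7-hydroxychroman-2-one (1 equiv); 2 4',5,7-tri-O-methylapigenin (3 equiv, excess recovered)
Product: 6 8-(7-hydroxy-2-oxochroman-6-yl)-5,7-dimethoxy-2-(4-methoxyphenyl)-4H-chromen-4-one, via phenoxyl radical 5 (not isolated)
Conditions: boron-doped diamond anode, platinum cathode, undivided cell, constant current 2.8 mA/cm2, about 2 F per mole of 4, Bu3NMe O3SOMe (0.09 M), HFIP, 50 °C
Reagents that add atoms: none
Why: Proposed new method: the closest known reaction type is the anodic dehydrogenative phenol–arene cross-coupling at boron-doped diamond in 1,1,1,3,3,3-hexafluoropropan-2-ol, known for phenols with simple alkoxyarenes and extended here to a chromone-fused, carbonyl-conjugated alkoxyarene as the nucleophile. Phenol 4 is the only free phenol and, with its pyranone saturated, the most easily oxidized ring in the cell, so it should lose one electron and one proton to give phenoxyl radical 5, which the fluorinated alcohol stabilizes by hydrogen bonding while it damps the nucleophilicity of unoxidized 4 and thereby homocoupling. Radical 5 should bond through C6 to C8 of flavone 2, the ring A carbon that is ortho to ring oxygen O1 and to the C7 methoxy group, para to the C5 methoxy group and only meta to the carbonyl-bearing C4a, after which loss of a second electron and a proton restores both benzene rings and the cathode releases H2. No ring is closed and no stereocenter is set; the new axis carries three ortho oxygen substituents and is left uncontrolled. Site selectivity is needed on both halves: in 5 the para position C4a is blocked and C8, between the phenol oxygen and the lactone oxygen, would give a tetra-ortho-substituted biaryl, which leaves C6 with its single ortho neighbour, and in 2 the C8–H is flanked by the unsubstituted ring oxygen whereas C6–H lies between two methoxy groups, one of them held toward it by the peri carbonyl, the same bias that directs electrophilic halogenation of 5,7-dialkoxyflavones to C8. Cross-coupling over homocoupling and overoxidation is served by the threefold excess of the methyl-capped flavone, which is harder to oxidize than any phenol present, and by stopping the electrolysis near 2 F per mole of 4.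

Step 4
Reactants: 6 8-(7-hydroxy-2-oxochroman-6-yl)-5,7-dimethoxy-2-(4-methoxyphenyl)-4H-chromen-4-one
Product: 8 8-(7-hydroxy-2-oxo-2H-chromen-6-yl)-5,7-dimethoxy-2-(4-methoxyphenyl)-4H-chromen-4-one, via para-quinone methide 7 (not isolated)
Conditions: DDQ (1.2 equiv), 1,4-dioxane, 80 °C
Reagents that add atoms: none
Why: DDQ dehydrogenation of a para-alkylphenol: hydride abstraction from benzylic C4, para to the free C7 hydroxyl, should give para-quinone methide 7, which tautomerizes by loss of the C3 proton next to the lactone carbonyl to the aromatic coumarin, the methyl-capped flavone half offering no comparably activated C–H bond.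

Step 5
Reactants: 8 8-(7-hydroxy-2-oxo-2H-chromen-6-yl)-5,7-dimethoxy-2-(4-methoxyphenyl)-4H-chromen-4-one
Product: 10 5,7-dihydroxy-8-(7-hydroxy-2-oxo-2H-chromen-6-yl)-2-(4-hydroxyphenyl)-4H-chromen-4-one (CNP0240623.0), via tetrakis(dibromoboryl) ether 9 (not isolated)
Conditions: BBr3 (12 equiv), CH2Cl2, −78 °C to rt; then H2O, 0 °C
Reagents that add atoms: none
Why: Lewis-acid ether cleavage: BBr3 coordinates each methoxy oxygen and bromide removes the methyl group as MeBr, giving aryl borate 9 that aqueous work-up hydrolyzes to the free phenols, while the coumarin lactone and both pyranones should tolerate the reagent at or below room temperature.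

**Compound list**

1 | apigenin, 5,7-dihydroxy-2-(4-hydroxyphenyl)-4H-chromen-4-one | O=c1cc(-c2ccc(O)cc2)oc2cc(O)cc(O)c12 | starting material
2 | 4',5,7-tri-O-methylapigenin, 5,7-dimethoxy-2-(4-methoxyphenyl)-4H-chromen-4-one | COc1ccc(-c2cc(=O)c3c(OC)cc(OC)cc3o2)cc1 | intermediate
3 | umbelliferone, 7-hydroxy-2H-chromen-2-one | O=c1ccc2ccc(O)cc2o1 | starting material
4 | 7-hydroxychroman-2-one (7-hydroxy-3,4-dihydrocoumarin) | O=C1CCc2ccc(O)cc2O1 | intermediate
5 | 2-oxochroman-7-yloxyl, the phenoxyl radical of 4 | [O]c1ccc2CCC(=O)Oc2c1 | intermediate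
6 | 8-(7-hydroxy-2-oxochroman-6-yl)-5,7-dimethoxy-2-(4-methoxyphenyl)-4H-chromen-4-one | COc1ccc(-c2cc(=O)c3c(OC)cc(OC)c(-c4cc5c(cc4O)OC(=O)CC5)c3o2)cc1 | intermediate
7 | 6-[5,7-dimethoxy-2-(4-methoxyphenyl)-4-oxo-4H-chromen-8-yl]-3H-chromene-2,7-dione (para-quinone methide) | COc1ccc(-c2cc(=O)c3c(OC)cc(OC)c(C4=CC5=CCC(=O)OC5=CC4=O)c3o2)cc1 | intermediate
8 | 8-(7-hydroxy-2-oxo-2H-chromen-6-yl)-5,7-dimethoxy-2-(4-methoxyphenyl)-4H-chromen-4-one | COc1ccc(-c2cc(=O)c3c(OC)cc(OC)c(-c4cc5ccc(=O)oc5cc4O)c3o2)cc1 | intermediate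
9 | tetrakis(dibromoboryl) ether of 10 (idealized aryl borate before hydrolysis) | BrB(Br)Oc1ccc(-c2cc(=O)c3c(OB(Br)Br)cc(OB(Br)Br)c(-c4cc5ccc(=O)oc5cc4OB(Br)Br)c3o2)cc1 | intermediate
10 | 5,7-dihydroxy-8-(7-hydroxy-2-oxo-2H-chromen-6-yl)-2-(4-hydroxyphenyl)-4H-chromen-4-one (CNP0240623.0) | O=c1ccc2cc(-c3c(O)cc(O)c4c(=O)cc(-c5ccc(O)cc5)oc34)c(O)cc2o1 | target

**Step count and risks**

Total step count: 5. Longest linear sequence: 4 steps (steps 1, 3, 4, 5, or equally steps 2, 3, 4, 5).

Steps most likely to fail:

Step 3 (labelled step). What may go wrong: the phenoxyl radical may be intercepted by unoxidized phenol (homocoupling) faster than by the carbonyl-conjugated flavone, bond formation may stray to flavone C6 or coumarin C8, or the product phenol may be oxidized further. Fallback by known chemistry, setting out from compound 2 and coming back at compound 8. Electrophilic iodination of 2 (N-iodosuccinimide, CF3CO2H, MeCN) should give 8-iodo-5,7-dimethoxy-2-(4-methoxyphenyl)-4H-chromen-4-one F1. The coumarin half is made with the halogen position fixed by the starting material: von Pechmann condensation of commercial 4-bromoresorcinol with malic acid in concentrated H2SO4 should give 6-bromo-7-hydroxy-2H-chromen-2-one F2. Protection (MOMCl, iPr2NEt, CH2Cl2) gives 6-bromo-7-(methoxymethoxy)-2H-chromen-2-one F3, and Miyaura borylation (bis(pinacolato)diboron, Pd(dppf)Cl2, KOAc, dioxane, 90 °C) gives 7-(methoxymethoxy)-6-(4,4,5,5-tetramethyl-1,3,2-dioxaborolan-2-yl)-2H-chromen-2-one F4. Suzuki–Miyaura coupling of F1 with F4 (Pd(OAc)2, SPhos, K3PO4, toluene–water, 90 °C) should give 5,7-dimethoxy-8-[7-(methoxymethoxy)-2-oxo-2H-chromen-6-yl]-2-(4-methoxyphenyl)-4H-chromen-4-one F5. HCl in MeOH then removes the acetal and returns to the route at compound 8, so that step 4 is bypassed and step 5 follows.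

Step 4. What may go wrong: the quinone methide may be trapped by water or by the hydroquinone by-product instead of tautomerizing, or the hydroxybiaryl may undergo oxidative coupling. Fallback setting out from compound 6 and coming back at compound 8. Silylation (tBuMe2SiCl, imidazole, DMF) gives 8-{7-[(tert-butyldimethylsilyl)oxy]-2-oxochroman-6-yl}-5,7-dimethoxy-2-(4-methoxyphenyl)-4H-chromen-4-one F6. α-Selenenylation of the lactone (LiN(SiMe3)2, THF, −78 °C, then PhSeBr) gives 8-{7-[(tert-butyldimethylsilyl)oxy]-2-oxo-3-(phenylselanyl)chroman-6-yl}-5,7-dimethoxy-2-(4-methoxyphenyl)-4H-chromen-4-one F7, racemic at C3. H2O2 and pyridine in CH2Cl2 at 0 °C oxidize it to 8-{7-[(tert-butyldimethylsilyl)oxy]-2-oxo-3-(phenylseleninyl)chroman-6-yl}-5,7-dimethoxy-2-(4-methoxyphenyl)-4H-chromen-4-one F8. This selenoxide should undergo syn-elimination toward C4 to give 8-{7-[(tert-butyldimethylsilyl)oxy]-2-oxo-2H-chromen-6-yl}-5,7-dimethoxy-2-(4-methoxyphenyl)-4H-chromen-4-one F9. Bu4NF in THF then frees the phenol and returns to the route at compound 8.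

Step 5. What may go wrong: incomplete cleavage of the C7 and C4' methyl ethers, or acid-promoted opening of the flavone pyranone and reclosure onto the C5 oxygen (Wessely–Moser rearrangement), which would move the coumarin from C8 to C6. Fallback that changes the protecting group, setting out from compound 1 and coming back at compound 10. Benzylation (BnBr, K2CO3, DMF, 80 °C) gives 5,7-bis(benzyloxy)-2-[4-(benzyloxy)phenyl]-4H-chromen-4-one F10. The anodic coupling of step 3 with phenol 4 (again via radical 5) would give 5,7-bis(benzyloxy)-2-[4-(benzyloxy)phenyl]-8-(7-hydroxy-2-oxochroman-6-yl)-4H-chromen-4-one F11. DDQ as in step 4 would pass through 6-{5,7-bis(benzyloxy)-2-[4-(benzyloxy)phenyl]-4-oxo-4H-chromen-8-yl}-3H-chromene-2,7-dione F12 to 5,7-bis(benzyloxy)-2-[4-(benzyloxy)phenyl]-8-(7-hydroxy-2-oxo-2H-chromen-6-yl)-4H-chromen-4-one F13. BCl3 with pentamethylbenzene as benzyl-cation scavenger (CH2Cl2, −78 °C) then removes the three benzyl groups at low temperature by way of the tetrakis(dichloroboryl) ether of the target F14, which aqueous work-up hydrolyzes to compound 10.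

**Further compounds**

F1 | step 3 | 8-iodo-5,7-dimethoxy-2-(4-methoxyphenyl)-4H-chromen-4-one | COc1ccc(-c2cc(=O)c3c(OC)cc(OC)c(I)c3o2)cc1
F2 | step 3 | 6-bromo-7-hydroxy-2H-chromen-2-one | O=c1ccc2cc(Br)c(O)cc2o1
F3 | step 3 | 6-bromo-7-(methoxymethoxy)-2H-chromen-2-one | COCOc1cc2oc(=O)ccc2cc1Br
F4 | step 3 | 7-(methoxymethoxy)-6-(4,4,5,5-tetramethyl-1,3,2-dioxaborolan-2-yl)-2H-chromen-2-one | COCOc1cc2oc(=O)ccc2cc1B1OC(C)(C)C(C)(C)O1
F5 | step 3 | 5,7-dimethoxy-8-[7-(methoxymethoxy)-2-oxo-2H-chromen-6-yl]-2-(4-methoxyphenyl)-4H-chromen-4-one | COCOc1cc2oc(=O)ccc2cc1-c1c(OC)cc(OC)c2c(=O)cc(-c3ccc(OC)cc3)oc12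
F6 | step 4 | 8-{7-[(tert-butyldimethylsilyl)oxy]-2-oxochroman-6-yl}-5,7-dimethoxy-2-(4-methoxyphenyl)-4H-chromen-4-one | COc1ccc(-c2cc(=O)c3c(OC)cc(OC)c(-c4cc5c(cc4O[Si](C)(C)C(C)(C)C)OC(=O)CC5)c3o2)cc1
F7 | step 4 | 8-{7-[(tert-butyldimethylsilyl)oxy]-2-oxo-3-(phenylselanyl)chroman-6-yl}-5,7-dimethoxy-2-(4-methoxyphenyl)-4H-chromen-4-one (racemic at C3) | COc1ccc(-c2cc(=O)c3c(OC)cc(OC)c(-c4cc5c(cc4O[Si](C)(C)C(C)(C)C)OC(=O)C([Se]c6ccccc6)C5)c3o2)cc1
F8 | step 4 | 8-{7-[(tert-butyldimethylsilyl)oxy]-2-oxo-3-(phenylseleninyl)chroman-6-yl}-5,7-dimethoxy-2-(4-methoxyphenyl)-4H-chromen-4-one (selenoxide, not isolated) | COc1ccc(-c2cc(=O)c3c(OC)cc(OC)c(-c4cc5c(cc4O[Si](C)(C)C(C)(C)C)OC(=O)C([Se](=O)c6ccccc6)C5)c3o2)cc1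
F9 | step 4 | 8-{7-[(tert-butyldimethylsilyl)oxy]-2-oxo-2H-chromen-6-yl}-5,7-dimethoxy-2-(4-methoxyphenyl)-4H-chromen-4-one | COc1ccc(-c2cc(=O)c3c(OC)cc(OC)c(-c4cc5ccc(=O)oc5cc4O[Si](C)(C)C(C)(C)C)c3o2)cc1
F10 | step 5 | 5,7-bis(benzyloxy)-2-[4-(benzyloxy)phenyl]-4H-chromen-4-one | O=c1cc(-c2ccc(OCc3ccccc3)cc2)oc2cc(OCc3ccccc3)cc(OCc3ccccc3)c12
F11 | step 5 | 5,7-bis(benzyloxy)-2-[4-(benzyloxy)phenyl]-8-(7-hydroxy-2-oxochroman-6-yl)-4H-chromen-4-one | O=C1CCc2cc(-c3c(OCc4ccccc4)cc(OCc4ccccc4)c4c(=O)cc(-c5ccc(OCc6ccccc6)cc5)oc34)c(O)cc2O1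
F12 | step 5 | 6-{5,7-bis(benzyloxy)-2-[4-(benzyloxy)phenyl]-4-oxo-4H-chromen-8-yl}-3H-chromene-2,7-dione (para-quinone methide, not isolated) | O=C1CC=C2C=C(c3c(OCc4ccccc4)cc(OCc4ccccc4)c4c(=O)cc(-c5ccc(OCc6ccccc6)cc5)oc34)C(=O)C=C2O1
F13 | step 5 | 5,7-bis(benzyloxy)-2-[4-(benzyloxy)phenyl]-8-(7-hydroxy-2-oxo-2H-chromen-6-yl)-4H-chromen-4-one | O=c1ccc2cc(-c3c(OCc4ccccc4)cc(OCc4ccccc4)c4c(=O)cc(-c5ccc(OCc6ccccc6)cc5)oc34)c(O)cc2o1
F14 | step 5 | tetrakis(dichloroboryl) ether of the target (idealized aryl borate, not isolated) | O=c1ccc2cc(-c3c(OB(Cl)Cl)cc(OB(Cl)Cl)c4c(=O)cc(-c5ccc(OB(Cl)Cl)cc5)oc34)c(OB(Cl)Cl)cc2o1
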